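In the epsilon run X read 24.0% at 1.25 d and 24.0% at 8.00 d, which is flat, and the delta run also goes flat, at a lower level. We therefore take Z to be the limiting reagent in both runs.

| setting | epsilon | delta | flask |
|---|---|---|---|
| X | 0.34 M | 0.34 M | 0.34 M |
| Z | 0.62 M (fed, over 5.0 h) | 0.97 M (fed, over 5.0 h) | 0.442 M (fed, over 5.0 h) |
| remark | run made earlier; the fed solution adds 0.10 times the starting volume | run made earlier; the fed solution adds 0.10 times the starting volume | the fed solution adds 0.10 times the starting volume |
| time |  |  | 8.0 d |

| run | time / d | X / % | Q / % |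
|---|---|---|---|
| epsilon | 1.25 | 24.0 | 15.6 |
| epsilon | 2.50 | 23.9 | 16.0 |
| epsilon | 3.00 | 24.2 | 16.0 |
| epsilon | 5.00 | 24.3 | 16.3 |
| epsilon | 6.00 | 24.2 | 16.4 |
| epsilon | 8.00 | 24.0 | 16.1 |
| delta | 0.625 | 5.6 | 4.7 |
| delta | 1.04 | 5.0 | 4.4 |
| delta | 1.67 | 5.0 | 4.0 |
| delta | 2.50 | 4.9 | 4.1 |
| delta | 3.00 | 4.8 | 3.8 |
| delta | 5.00 | 4.9 | 4.0 |
| delta | 8.00 | 4.6 | 3.3 |

(scatter of a reading: 0.3 percentage points)

- amounts are per litre of the starting volume; all of the dose is in the solution fed
- the numbers in the tables scatter with a standard deviation of 0.3 percentage points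
- candidate steps: X + Z -> Q + L; Z + Q -> J + L; Z + J -> G + L; Z + G <-> E + L; Z -> D

1. the X standing at 8.0 d, as a percentage of the X charged
2. the Q standing at 8.0 d, as a percentage of the X charged
3. the J standing at 8.0 d, as a percentage of the X charged
4. the G standing at 8.0 d, as a percentage of the X charged

Let τ = −ln(fraction of X left), using the mean of the last three readings of each run. We then ask how much Z one unit of τ costs.

epsilon: [Z] charged / [X] at the start = 1.82, τ = 1.42

delta: [Z] charged / [X] at the start = 2.85, τ = 3.04

Epsilon's Z price is 1.28, the Z charged per X for each unit of τ. Delta's is lower, at 0.937. Both are readings and carry the scatter. Between these two runs the price falls as τ grows, so we take the flask's price to depend on its own answer, and we go round twice, drawing a straight line through the two runs, which falls by 0.214 per unit of τ.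

flask: [Z] charged / [X] at the start = 1.30

first round: τ = 1.01, and the line there gives a price of 1.37

second round: τ = 0.948, so X = 38.7%

Turned round, the opposite outcome, X nearly gone, is what the delta run reached, at 2.85 Z per X. The flask carries about half of that, so we expect its X to end above delta's readings.

The forecast, reasoning that “The plateaus show Z is used up”, gave X 37.3%, below our figure, with Q 21.5%, J 16.5% and G 24%. The flask gives X 37.5%, Q 21.2%, J 19.6% and G 21.7%, with Z at 0% of its charge.

    X + Z → Q + L (k = 2.03 /M/h)
    Z + Q → J + L (k = 4.57 /M/h)
    Z + J → G + L (k = 4.24 /M/h)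
    Z + G ⇌ E + L (K = 2.20, k = 0.0627 /M/h)
    Z → D (k = 0.0295 /h)

The flask's result gives a price of 1.33, above epsilon's and below our second round's, and our X stands 1.2 percentage points too high. The neighbour flask has X cut to 0.14 M with Z unchanged, so it carries 3.16 Z per X. The first round gives τ = 2.46 and a price of 1.06. The second gives τ = 2.97, so X = 5.12%. That neighbour ends with Z at 0.0310% of its charge and X at 3.69%.

The runs were computed for an exercise, noise included.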